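**Retrosynthetic overview**

1. Target 15 ⇐ enone 14 (methylenation of the C8 carbonyl) ⇐ decalone 12 (C6–C7 dehydrogenation).
2. Key disconnection C8–C9 of ring B: 12 ⇐ seco keto ester 10. Forward, the C9 ketone carbon reacts with reversed polarity as a titanium ketyl (a d1 carbon) and attacks the C8 ester carbonyl, so two electrophilic carbonyl carbons are joined; C9–H is set on hydrolysis.
3. Side chain: C11–C12, from the methyl-ketone enolate of 7 and allylic bromide 8.
4. Ring A (C4, C5, C10) comes unchanged from dehydroabietic acid 1 with its two methyl-bearing quaternary carbons exchanging roles (abietane C10 → C4, abietane C4 → C10). Aryl C9 becomes C18 (CH2OAc), the CO2H carbon becomes C9 and aryl C8 becomes C8. This exchange converts the normal abietane into the ent-labdane series of the target.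
5. Ring order: ring A from the chiral pool; abietane rings B and C destroyed oxidatively; new ring B closed last by the C8–C9 coupling.

Assumption: dehydroabietic acid and methyl (2E)-4-bromo-3-methylbut-2-enoate are bought; atom labels C1–C20 are those of the target (labdane numbering) throughout.

**Route**

Step 1
Reactants: 1 dehydroabietic acid
Product: 3 1-[(1R,4aS,10aR)-1,4a-dimethyl-7-(propan-2-yl)-1,2,3,4,4a,9,10,10a-octahydrophenanthren-1-yl]ethan-1-one (methyl ketone), via dilithium gem-diolate 2 (not isolated)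
Conditions: MeLi (3.5 equiv), Et2O/THF, 0 °C → rt; then poured into cold 1 M HCl
Reagents that add atoms: methyllithium, C[Li]
Why: Organolithium addition to a lithium carboxylate (Gilman–van Ess ketone synthesis) stops at the ketone because the hindered gem-diolate survives until the acidic quench, and the three ring stereocentres taken from 1 are untouched.

Step 2
Reactants: 3 methyl ketone
Product: 4 (1S,2S,3R)-3-acetyl-2-(2-carboxyethyl)-1,3-dimethylcyclohexane-1-carboxylic acid
Conditions: RuCl3 hydrate (5 mol %), NaIO4 (20 equiv), CCl4/MeCN/H2O, rt, 48 h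
Reagents that add atoms: sodium periodate, [Na+].[O-]I(=O)(=O)=O; water, O
Why: RuO4-catalysed arene degradation (Sharpless conditions) burns the electron-rich trialkylbenzene ring down to the two carbons bonded to sp3 carbon, which remain as CO2H groups, while the ketone and the quaternary centres are inert, so C4, C5 and C10 keep the configuration of 1.

Step 3
Reactants: 4 keto diacid
Product: 5 (1S,2S,3R)-3-acetyl-2-(3-methoxy-3-oxopropyl)-1,3-dimethylcyclohexane-1-carboxylic acid
Conditions: MeOH, H2SO4 (cat.), rt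
Reagents that add atoms: methanol, CO
Why: Fischer esterification is selective on steric grounds, since the primary propanoic acid esterifies at room temperature whereas the carboxyl on the quaternary ring carbon does not.

Step 4
Reactants: 5 keto acid ester
Product: 6 methyl 3-[(1R,2R,6S)-2-acetyl-6-(hydroxymethyl)-2,6-dimethylcyclohexyl]propanoate
Conditions: BH3·THF (1.3 equiv), THF, −10 → 0 °C; then aq. NaHCO3
Reagents that add atoms: none
Why: Borane reduction of a carboxylic acid (through the acyloxyborane) is faster than reduction of an ester or of a ketone flanked by a quaternary carbon, and gives the neopentyl alcohol that becomes C18.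

Step 5
Reactants: 6 hydroxy ketone
Product: 7 methyl 3-[(1R,2R,6S)-2-acetyl-6-(acetoxymethyl)-2,6-dimethylcyclohexyl]propanoate
Conditions: Ac2O, pyridine, DMAP (cat.), CH2Cl2, rt
Reagents that add atoms: acetic anhydride, CC(=O)OC(C)=O
Why: DMAP-catalysed O-acylation installs the acetate of the target and removes the only O–H before the enolate step.

Step 6
Reactants: 7 keto acetate; 8 methyl (2E)-4-bromo-3-methylbut-2-enoate
Product: 10 methyl (2E)-6-[(1R,2R,3S)-3-(acetoxymethyl)-2-(3-methoxy-3-oxopropyl)-1,3-dimethylcyclohexyl]-3-methyl-6-oxohex-2-enoate, via lithium enolate 9 (not isolated)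
Conditions: LiN(iPr)2 (1.05 equiv), THF, −78 °C; then 8 (1.3 equiv), DMPU, −78 → −20 °C
Reagents that add atoms: compound 8, BrC/C(C)=C/C(=O)OC
Why: Kinetic lithium enolate alkylation (SN2 at a primary allylic bromide) works because the acetyl methyl is the only enolisable position of the ketone and is more acidic than the ester and acetate C–H, and the E geometry of 8 is carried into C13=C14 unchanged.

Step 7
Reactants: 10 seco keto ester
Product: 12 methyl (2E)-5-[(1S,4aS,5S,8aR)-5-(acetoxymethyl)-5,8a-dimethyl-2-oxodecahydronaphthalen-1-yl]-3-methylpent-2-enoate, via cyclic methyl enol ether 11 (not isolated)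
Conditions: TiCl3(DME)1.5, Zn–Cu couple, DME, reflux, slow addition of 10 (high dilution); then 1 M HCl, THF, rt
Reagents that add atoms: water, O
Why: In this McMurry keto-ester cyclisation zerovalent titanium turns the C9 ketone into a nucleophilic ketyl (α-oxido carbanion) that attacks the C8 ester carbonyl to close ring B as the enol ether, and acidic hydrolysis protonates C9 anti to the axial C10 methyl so that this α-keto centre settles with the side chain equatorial, which is the C9 configuration of the target.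

Step 8
Reactants: 12 decalone
Product: 14 methyl (2E)-5-[(1S,4aS,5S,8aR)-5-(acetoxymethyl)-5,8a-dimethyl-2-oxo-1,2,4a,5,6,7,8,8a-octahydronaphthalen-1-yl]-3-methylpent-2-enoate, via trimethylsilyl enol ether 13 (not isolated)
Conditions: LiN(iPr)2 (1.1 equiv), TMSCl (premixed), THF, −78 °C; then Pd(OAc)2 (1.05 equiv), MeCN, rt
Reagents that add atoms: none
Why: In this Saegusa–Ito oxidation kinetic deprotonation takes the less hindered C7 methylene and not the tertiary C9–H, and Pd(OAc)2 converts the silyl enol ether into the C6=C7 enone by β-hydride elimination.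

Step 9
Reactants: 14 enone
Product: 15 methyl (2E)-5-[(1R,4aS,5S,8aS)-5-(acetoxymethyl)-5,8a-dimethyl-2-methylidene-1,2,4a,5,6,7,8,8a-octahydronaphthalen-1-yl]-3-methylpent-2-enoate
Conditions: Zn, CH2Br2, TiCl4, THF/CH2Cl2, 0 °C → rt
Reagents that add atoms: dibromomethane, BrCBr
Why: Takai–Lombardo methylenation converts the hindered, enolisable enone carbonyl into the exocyclic methylene under non-basic conditions that leave both esters, the C13=C14 geometry and the C9 centre untouched.

**Compound list**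

1 | dehydroabietic acid, (1R,4aS,10aR)-1,4a-dimethyl-7-(propan-2-yl)-1,2,3,4,4a,9,10,10a-octahydrophenanthrene-1-carboxylic acid | CC(C)C1=CC2=C(C=C1)[C@]3(CCC[C@@]([C@@H]3CC2)(C)C(=O)O)C | starting material
2 | dilithium gem-diolate from 1 and MeLi | CC(C)C1=CC2=C(C=C1)[C@]3(CCC[C@@]([C@@H]3CC2)(C)C(C)(O[Li])O[Li])C | intermediate
3 | 1-[(1R,4aS,10aR)-1,4a-dimethyl-7-(propan-2-yl)-1,2,3,4,4a,9,10,10a-octahydrophenanthren-1-yl]ethan-1-one | CC(C)C1=CC2=C(C=C1)[C@]3(CCC[C@@]([C@@H]3CC2)(C)C(C)=O)C | intermediate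
4 | (1S,2S,3R)-3-acetyl-2-(2-carboxyethyl)-1,3-dimethylcyclohexane-1-carboxylic acid | OC(=O)[C@]1(CCC[C@@]([C@@H]1CCC(=O)O)(C)C(C)=O)C | intermediate
5 | (1S,2S,3R)-3-acetyl-2-(3-methoxy-3-oxopropyl)-1,3-dimethylcyclohexane-1-carboxylic acid | OC(=O)[C@]1(CCC[C@@]([C@@H]1CCC(=O)OC)(C)C(C)=O)C | intermediate
6 | methyl 3-[(1R,2R,6S)-2-acetyl-6-(hydroxymethyl)-2,6-dimethylcyclohexyl]propanoate | OC[C@]1(CCC[C@@]([C@@H]1CCC(=O)OC)(C)C(C)=O)C | intermediate
7 | methyl 3-[(1R,2R,6S)-2-acetyl-6-(acetoxymethyl)-2,6-dimethylcyclohexyl]propanoate | CC(=O)OC[C@]1(CCC[C@@]([C@@H]1CCC(=O)OC)(C)C(C)=O)C | intermediate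
8 | methyl (2E)-4-bromo-3-methylbut-2-enoate | BrC/C(C)=C/C(=O)OC | starting material
9 | lithium enolate of 7 (at the acetyl methyl) | CC(=O)OC[C@]1(CCC[C@@]([C@@H]1CCC(=O)OC)(C)C(=C)O[Li])C | intermediate
10 | methyl (2E)-6-[(1R,2R,3S)-3-(acetoxymethyl)-2-(3-methoxy-3-oxopropyl)-1,3-dimethylcyclohexyl]-3-methyl-6-oxohex-2-enoate | CC(=O)OC[C@]1(CCC[C@@]([C@@H]1CCC(=O)OC)(C)C(=O)CC/C(C)=C/C(=O)OC)C | intermediate
11 | methyl (2E)-5-[(4aS,5S,8aR)-5-(acetoxymethyl)-2-methoxy-5,8a-dimethyl-3,4,4a,5,6,7,8,8a-octahydronaphthalen-1-yl]-3-methylpent-2-enoate | CC(=O)OC[C@]1(CCC[C@@]2([C@@H]1CCC(OC)=C2CC/C(C)=C/C(=O)OC)C)C | intermediate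
12 | methyl (2E)-5-[(1S,4aS,5S,8aR)-5-(acetoxymethyl)-5,8a-dimethyl-2-oxodecahydronaphthalen-1-yl]-3-methylpent-2-enoate | O=C1CC[C@@H]2[C@@](C)(COC(C)=O)CCC[C@@]2(C)[C@@H]1CC/C(C)=C/C(=O)OC | intermediate
13 | C7=C8 trimethylsilyl enol ether of 12 | C[Si](C)(C)OC1=CC[C@@H]2[C@@](C)(COC(C)=O)CCC[C@@]2(C)[C@@H]1CC/C(C)=C/C(=O)OC | intermediate
14 | methyl (2E)-5-[(1S,4aS,5S,8aR)-5-(acetoxymethyl)-5,8a-dimethyl-2-oxo-1,2,4a,5,6,7,8,8a-octahydronaphthalen-1-yl]-3-methylpent-2-enoate | O=C1C=C[C@@H]2[C@@](C)(COC(C)=O)CCC[C@@]2(C)[C@@H]1CC/C(C)=C/C(=O)OC | intermediate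
15 | methyl (2E)-5-[(1R,4aS,5S,8aS)-5-(acetoxymethyl)-5,8a-dimethyl-2-methylidene-1,2,4a,5,6,7,8,8a-octahydronaphthalen-1-yl]-3-methylpent-2-enoate (CNP0148290.1) | C=C1C=C[C@@H]2[C@@](C)(COC(C)=O)CCC[C@@]2(C)[C@@H]1CC/C(C)=C/C(=O)OC | target

**Totals**

Total steps: 9. Longest linear sequence: 9 steps (1 → 15); 8 is used as purchased.

**Three steps most likely to fail**

Step 7 (key ring closure). The large excess of low-valent titanium may reduce the enoate or strip the acetate, and the ketone is neopentyl. The fallback sets out from 7 and comes back at 14; it closes the ring before the enoate exists. Enolate 9 is alkylated with allyl bromide instead of 8 to give the pent-4-enoyl ketone F3. The same TiCl3(DME)1.5/Zn–Cu cyclisation gives the cyclic methyl enol ether F4, and hydrolysis gives the 9-(but-3-enyl) decalone F5. Saegusa–Ito oxidation through the trimethylsilyl enol ether F6 gives the butenyl enone F7. Tsuji–Wacker oxidation (PdCl2, CuCl, O2, DMF/H2O) of the terminal vinyl group gives the enone methyl ketone F8. A Horner–Wadsworth–Emmons reaction (trimethyl phosphonoacetate, NaH, THF) takes the unhindered methyl ketone rather than the hindered conjugated ring ketone and gives 14 after removal of the minor Z isomer.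

Step 2 (arene degradation). RuO4 can oxidise the benzylic C7 methylene first; the resulting aryl ketone deactivates the ring and leads to a chain one carbon short. The fallback sets out from 3 and comes back at 4; it activates the ring before cleaving it. Nitration (HNO3/H2SO4, 0 °C) gives the 6,8-dinitro ketone F1 (abietane positions 12 and 14). Hydrogenation (H2, Pd/C, EtOAc) gives the 6,8-diamino ketone F2. Its electron-rich ring is consumed by RuCl3/NaIO4 (or KMnO4) at 0 °C, faster than benzylic oxidation, to give 4.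

Step 8 (regioselective dehydrogenation). The amide base can also remove a γ-proton of the enoate, and any C8=C9 silyl enol ether would be lost. The fallback sets out from 12 and comes back at 15; it methylenates first and introduces the C6=C7 bond by allylic oxidation and elimination. Takai–Lombardo methylenation of 12 (Zn, CH2Br2, TiCl4) gives the 8(17)-ene F9. Allylic hydroxylation with SeO2 (cat.)/t-BuOOH in CH2Cl2 gives the axial C7 allylic alcohol F10. Dehydration with Burgess reagent (benzene, 50 °C) toward C6 gives 15.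

**Further compounds**

F1 | step 2 | 1-[(1R,4aS,10aR)-1,4a-dimethyl-6,8-dinitro-7-(propan-2-yl)-1,2,3,4,4a,9,10,10a-octahydrophenanthren-1-yl]ethan-1-one | CC(C)C1=C([N+](=O)[O-])C2=C(C=C1[N+](=O)[O-])[C@]3(CCC[C@@]([C@@H]3CC2)(C)C(C)=O)C
F2 | step 2 | 1-[(1R,4aS,10aR)-6,8-diamino-1,4a-dimethyl-7-(propan-2-yl)-1,2,3,4,4a,9,10,10a-octahydrophenanthren-1-yl]ethan-1-one | CC(C)C1=C(N)C2=C(C=C1N)[C@]3(CCC[C@@]([C@@H]3CC2)(C)C(C)=O)C
F3 | step 7 | methyl 3-[(1R,2R,6S)-6-(acetoxymethyl)-2,6-dimethyl-2-(pent-4-enoyl)cyclohexyl]propanoate | CC(=O)OC[C@]1(CCC[C@@]([C@@H]1CCC(=O)OC)(C)C(=O)CCC=C)C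
F4 | step 7 | cyclic methyl enol ether (C8–OMe, C8=C9) carrying a but-3-enyl chain at C9, ring configuration as in 11 | CC(=O)OC[C@]1(CCC[C@@]2([C@@H]1CCC(OC)=C2CCC=C)C)C
F5 | step 7 | [(1S,4aR,5S,8aS)-5-(but-3-en-1-yl)-1,4a-dimethyl-6-oxodecahydronaphthalen-1-yl]methyl acetate (but-3-enyl analogue of 12) | O=C1CC[C@@H]2[C@@](C)(COC(C)=O)CCC[C@@]2(C)[C@@H]1CCC=C
F6 | step 7 | C7=C8 trimethylsilyl enol ether of F5 | C[Si](C)(C)OC1=CC[C@@H]2[C@@](C)(COC(C)=O)CCC[C@@]2(C)[C@@H]1CCC=C
F7 | step 7 | but-3-enyl analogue of enone 14 (C6=C7, C8=O, same ring configuration) | O=C1C=C[C@@H]2[C@@](C)(COC(C)=O)CCC[C@@]2(C)[C@@H]1CCC=C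
F8 | step 7 | 3-oxobutyl analogue of enone 14 (C13 methyl ketone, same ring configuration) | O=C1C=C[C@@H]2[C@@](C)(COC(C)=O)CCC[C@@]2(C)[C@@H]1CCC(C)=O
F9 | step 8 | methyl (2E)-5-[(1R,4aS,5S,8aS)-5-(acetoxymethyl)-5,8a-dimethyl-2-methylidenedecahydronaphthalen-1-yl]-3-methylpent-2-enoate | C=C1CC[C@@H]2[C@@](C)(COC(C)=O)CCC[C@@]2(C)[C@@H]1CC/C(C)=C/C(=O)OC
F10 | step 8 | C7 axial allylic alcohol of F9 (hydroxyl cis to H-5 and H-9, trans to the C10 methyl) | C=C1[C@@H](O)C[C@@H]2[C@@](C)(COC(C)=O)CCC[C@@]2(C)[C@@H]1CC/C(C)=C/C(=O)OC
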